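The stirred, closed vessel holds substrate and coupling partner, and the readings so far follow this very flask.

common to all: substrate 0.80 M

|  | coupling partner | remark | time |
|---|---|---|---|
| theta | 2 equiv | the very flask that is asked about, followed so far |  |
| flask | 2.00 equiv |  | 10 min |

theta run (percent of the substrate charged)

| time / min | single product / % | substrate / % |
|---|---|---|
| 0.167 | 29 | 68 |
| 0.200 | 31 | 61 |
| 0.417 | 36 | 40 |
| 0.833 | 29 | 20 |
| 1.50 | 16 | 6 |
| 3.00 | 2 | 2 |

(each reading ± 1.5 percentage points)

- the moment within 10 min at which there is most single product
- the amount of single product, in percent of the substrate charged, at that time



Build the flask up one process at a time, starting from its end: by 3.00 min the readings show single product at 2% and substrate at 2%. The top therefore lies early.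

First take just the main step, with a the first-order constant of substrate loss. Read at 0.417 min:

a = 2.20 min⁻¹

With this step by itself, single product simply climbs, so a top needs a second process.

Add a first-order loss of single product with constant b. At the top, making equals loss, so a × substrate = b × single product. That gives the crossing ratio r = a/b, single product over substrate at the top (a selectivity factor). The highest reading gives:

r = 0.900
b = a/r = 2.44 min⁻¹
top time = ln(r)/(a − b) = 0.432 min
top height = r·exp(−a × top time) = 34.9%

Then add the rest: the coupling partner is consumed too, so a should ease, but r, taken at the top, carries that state with it. Your reckoning stands.

The forecast says 0.43 min and 37%, from “two nearly equal rate constants”. Its time matches yours, and your height is lower.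

This flask gives 0.427 min and 36.3%.

    single product → over-reaction product (k = 0.0289 s⁻¹)
    substrate + coupling partner → single product (k = 0.0274 L mol⁻¹ s⁻¹)
    coupling partner + single product ⇌ double product (K = 0.540 L mol⁻¹, k = 0.00468 L mol⁻¹ s⁻¹)

With r at 0.900, that top implies substrate at 40.3%, and this flask holds 40.2% at 0.427 min, the best time. The path to over-reaction product has the largest single effect on the height: removing it lifts the top from 36.3% to 76.1%. In the neighbour with 0.48 M substrate at the same equivalents, a scales with concentration to 1.32 min⁻¹ while b is held, so r becomes 0.540 and the reckoned height 26.2%; that flask's top stands at 29.2%.

The earlier runs and the new flask were computed for an exercise; scatter was added.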